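The fused butyrolactone is disconnected at its carbonyl–α-carbon bond (C-14–C-13, tuberostemonine numbering): C-14 is retraced to carbon monoxide held on O-11 and C-13/C-15 to an ethynyl group on C-12. The step exploits the trans O-11/C-12 relationship on the nine-membered ring and the fact that C-13 carries only a methyl group; the pendant lactone (C-21–C-20) has the same pattern. In one operation a palladium-catalysed cyclocarbonylation of diol-diyne 32 closes both α-methylene lactones by 5-exo-dig alkoxycarbonyl insertion; one hydrogenation then sets both methyl centres. Compound 32 comes from a twelve-membered amine whose nitrogen opens a temporary γ-lactone across the ring to give the bridged lactam.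

Key step: step 20

Remark: atom labels follow the tuberostemonine numbering: C-1 ring ketone, C-2, C-3 (N–CH), N-4, C-5 to C-8, C-9, C-9a (lactam C=O), C-10 (ethyl-bearing), C-11 (O–CH), C-12, C-13, C-14 (fused lactone C=O), C-15 (13-methyl), C-18 (O–CH of the pendant lactone), C-19, C-20, C-21 (pendant lactone C=O).
Remark: (S)-but-3-yn-2-ol, Boc-L-pyroglutamic acid methyl ester and 3-bromo-1-(trimethylsilyl)prop-1-yne are taken as commercial.

**Route**

Step 1
Reactants: 1 (S)-but-3-yn-2-ol; 2 5-bromopent-1-ene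
Product: 3 (S)-non-8-en-3-yn-2-ol
Conditions: n-BuLi (2.1 equiv), THF/DMPU, −78 → 25 °C
Reagents that add atoms: none
Why: The alkoxide–acetylide dianion should be alkylated at carbon by the primary bromide (acetylide SN2 alkylation), leaving the carbinol centre untouched.

Step 2
Reactants: 3 (S)-non-8-en-3-yn-2-ol
Product: 4 (2S,3E)-nona-3,8-dien-2-ol
Conditions: LiAlH4, THF, 0 → 65 °C
Reagents that add atoms: none
Why: Hydroxyl-directed trans-hydroalumination of the propargylic alcohol should give the (E)-allylic alcohol needed for a chair Claisen transition state.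

Step 3
Reactants: 4 (2S,3E)-nona-3,8-dien-2-ol; 5 butanoyl chloride
Product: 6 (2S,3E)-nona-3,8-dien-2-yl butanoate
Conditions: pyridine, DMAP (cat.), CH2Cl2, 0 °C
Reagents that add atoms: none
Why: Routine acylation of the secondary allylic alcohol.

Step 4
Reactants: 6 (2S,3E)-nona-3,8-dien-2-yl butanoate
Product: 9 (2R,3R)-2-ethyl-3-[(E)-prop-1-enyl]oct-7-enoic acid, via silyl ketene acetal 7 (not isolated), via trimethylsilyl ester 8 (not isolated)
Conditions: LiN(i-Pr)2, THF, −78 °C; Me3SiCl; → 60 °C; then 1 M NaOH, then HCl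
Reagents that add atoms: none
Why: Ireland–Claisen rearrangement of the kinetic E(O)-enolate through a chair transition state with the carbinol methyl equatorial should transfer the carbinol chirality to C-9 and C-10 (anti, 2R,3R) and leave an (E)-propenyl group.

Step 5
Reactants: 9 (2R,3R)-2-ethyl-3-[(E)-prop-1-enyl]oct-7-enoic acid
Product: 10 (2R,3R)-2-ethyl-3-[(E)-prop-1-enyl]oct-7-en-1-ol
Conditions: LiAlH4, Et2O, 0 °C
Reagents that add atoms: none
Why: Hydride reduction of the acid to the primary alcohol.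

Step 6
Reactants: 10 (2R,3R)-2-ethyl-3-[(E)-prop-1-enyl]oct-7-en-1-ol
Product: 11 (2R,3R)-2-ethyl-3-[(E)-prop-1-enyl]oct-7-enal
Conditions: Dess–Martin periodinane, NaHCO3, CH2Cl2, 0 °C
Reagents that add atoms: none
Why: Buffered Dess–Martin oxidation should give the α-branched aldehyde without epimerising C-10.

Step 7
Reactants: 12 1-tert-butyl 2-methyl (S)-5-oxopyrrolidine-1,2-dicarboxylate
Product: 13 1-tert-butyl 2-methyl (2S,4R)-4-hydroxy-5-oxopyrrolidine-1,2-dicarboxylate
Conditions: LiN(SiMe3)2, THF, −78 °C; then 2-(phenylsulfonyl)-3-phenyloxaziridine, −78 °C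
Reagents that add atoms: 2-(phenylsulfonyl)-3-phenyloxaziridine, O=S(=O)(N1OC1c1ccccc1)c1ccccc1
Why: Enolate hydroxylation by the N-sulfonyloxaziridine should occur anti to the C-2 ester and give the trans (4R) alcohol, a protected precursor of the C-1 ketone.

Step 8
Reactants: 13 1-tert-butyl 2-methyl (2S,4R)-4-hydroxy-5-oxopyrrolidine-1,2-dicarboxylate
Product: 14 1-tert-butyl 2-methyl (2S,4R)-4-[(tert-butyldiphenylsilyl)oxy]-5-oxopyrrolidine-1,2-dicarboxylate
Conditions: t-BuPh2SiCl, imidazole, DMF, 25 °C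
Reagents that add atoms: tert-butyl(chloro)diphenylsilane, CC(C)(C)[Si](Cl)(c1ccccc1)c1ccccc1
Why: Silylation with a group chosen to survive CF3CO2H and the later organometallic steps.

Step 9
Reactants: 14 1-tert-butyl 2-methyl (2S,4R)-4-[(tert-butyldiphenylsilyl)oxy]-5-oxopyrrolidine-1,2-dicarboxylate; 15 ethynyltrimethylsilane
Product: 16 methyl (2S,4R)-2-[(tert-butoxycarbonyl)amino]-4-[(tert-butyldiphenylsilyl)oxy]-5-oxo-7-(trimethylsilyl)hept-6-ynoate
Conditions: 15, n-BuLi, THF, −78 °C; then 14, −78 °C; AcOH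
Reagents that add atoms: none
Why: The N-Boc-activated lactam carbonyl should be opened by the lithium acetylide at −78 °C faster than the methyl ester reacts (imide-type acyl substitution), giving the ynone.

Step 10
Reactants: 16 methyl (2S,4R)-2-[(tert-butoxycarbonyl)amino]-4-[(tert-butyldiphenylsilyl)oxy]-5-oxo-7-(trimethylsilyl)hept-6-ynoate
Product: 17 methyl (2S,4R,5R)-2-[(tert-butoxycarbonyl)amino]-4-[(tert-butyldiphenylsilyl)oxy]-5-hydroxy-7-(trimethylsilyl)hept-6-ynoate
Conditions: RuCl[(S,S)-TsDPEN](p-cymene) (2 mol %), i-PrOH, 25 °C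
Reagents that add atoms: none
Why: Noyori-type asymmetric transfer hydrogenation of the alkynyl ketone under catalyst control should give the (5R) propargylic alcohol, whose chirality is later relayed to C-12.

Step 11
Reactants: 17 methyl (2S,4R,5R)-2-[(tert-butoxycarbonyl)amino]-4-[(tert-butyldiphenylsilyl)oxy]-5-hydroxy-7-(trimethylsilyl)hept-6-ynoate
Product: 18 methyl (2S,4R,5R)-2-[(tert-butoxycarbonyl)amino]-4-[(tert-butyldiphenylsilyl)oxy]-5-[(methylsulfonyl)oxy]-7-(trimethylsilyl)hept-6-ynoate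
Conditions: MeSO2Cl, Et3N, CH2Cl2, −78 → 0 °C
Reagents that add atoms: methanesulfonyl chloride, CS(Cl)(=O)=O
Why: Mesylation with retention activates the propargylic position.

Step 12
Reactants: 18 methyl (2S,4R,5R)-2-[(tert-butoxycarbonyl)amino]-4-[(tert-butyldiphenylsilyl)oxy]-5-[(methylsulfonyl)oxy]-7-(trimethylsilyl)hept-6-ynoate; 11 (2R,3R)-2-ethyl-3-[(E)-prop-1-enyl]oct-7-enal
Product: 20 methyl (2S,4R,5R,6S,7R,8R)-2-[(tert-butoxycarbonyl)amino]-4-[(tert-butyldiphenylsilyl)oxy]-7-ethyl-6-hydroxy-8-[(E)-prop-1-enyl]-5-[(trimethylsilyl)ethynyl]tridec-12-enoate, via allenylindium reagent 19 (not isolated)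
Conditions: PdCl2(dppf) (5 mol %), InI (1.5 equiv), THF/HMPA 3:1, 25 °C
Reagents that add atoms: none
Why: Zerovalent palladium should displace the mesylate anti (SN2′), InI transmetalates to the allenylindium, and a cyclic SE2′ addition to the aldehyde gives the anti homopropargylic alcohol with net inversion at C-12, the reagent's facial preference coinciding with Felkin–Anh attack on the α-branched aldehyde; this sets C-11 and C-12.

Step 13
Reactants: 20 the anti homopropargylic alcohol
Product: 22 lactol aldehyde (C-9a aldehyde closed onto O-11 as a 2-hydroxytetrahydrofuran, anomer mixture; C-5 aldehyde free; other centres as in 20), via hydroxy dialdehyde 21 (not isolated)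
Conditions: OsO4 (2 mol %), NaIO4, 2,6-lutidine, dioxane/H2O, 25 °C
Reagents that add atoms: osmium tetroxide (catalytic oxygen carrier), O=[Os](=O)(=O)=O; sodium periodate, [Na+].[O-]I(=O)(=O)=O
Why: Lemieux–Johnson oxidation should cleave both alkenes but not the silylalkyne, and O-11 should trap the C-9a aldehyde at once as the five-membered lactol, which differentiates it from the C-5 aldehyde.

Step 14
Reactants: 22 lactol aldehyde
Product: 23 γ-lactone aldehyde (O-11–C-9a lactone, all-cis; C-5 aldehyde free)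
Conditions: Ag2CO3 on Celite, benzene, 80 °C
Reagents that add atoms: none
Why: Fétizon oxidation converts lactols into lactones and should leave the aldehyde untouched.

Step 15
Reactants: 23 γ-lactone aldehyde
Product: 26 twelve-membered secondary amine (N-4–C-5 bond formed; lactone, ester, silyl groups intact), via ammonium trifluoroacetate 24 (not isolated), via macrocyclic imine 25 (not isolated)
Conditions: CF3CO2H, CH2Cl2, 0 °C; concentrate; then NaBH(OAc)3, AcOH, ClCH2CH2Cl (1 mM), 25 °C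
Reagents that add atoms: none
Why: Boc removal followed by intramolecular reductive amination at high dilution should close the twelve-membered ring; no stereocentre is formed.

Step 16
Reactants: 26 twelve-membered secondary amine
Product: 27 bridged lactam methyl ester (caprolactam N-4–C-9a bridging the nine-membered ring; free 11-OH; 12-(trimethylsilyl)ethynyl; 1-OTBDPS; 3-CO2Me; (1R,3S,9S,10R,11S,12R))
Conditions: 2-hydroxypyridine (20 mol %), toluene, 90 °C
Reagents that add atoms: none
Why: Aminolysis of the γ-lactone by the ring nitrogen through a seven-membered transition state (bifunctional catalysis) should give the bridged lactam and release O-11 as the free alcohol.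

Step 17
Reactants: 27 bridged lactam methyl ester
Product: 28 Weinreb amide (3-C(=O)N(OMe)Me; otherwise as 27)
Conditions: MeNH(OMe)·HCl, i-PrMgCl, THF, −20 °C
Reagents that add atoms: N,O-dimethylhydroxylamine hydrochloride, CNOC.Cl
Why: The chloromagnesium amide converts the methyl ester directly into the Weinreb amide at low temperature.

Step 18
Reactants: 28 Weinreb amide; 29 3-bromo-1-(trimethylsilyl)prop-1-yne
Product: 30 β,γ-alkynyl ketone (C-18 ketone bearing CH2C≡CSiMe3; otherwise as 27)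
Conditions: 29, Mg, HgCl2 (cat.), Et2O, 0 °C; then 28, THF, −78 → −30 °C
Reagents that add atoms: none
Why: Weinreb ketone synthesis: the propargyl/allenyl Grignard reagent should add once through the chelated intermediate to give the β,γ-alkynyl ketone.

Step 19
Reactants: 30 β,γ-alkynyl ketone
Product: 32 diol-diyne (11-OH with 12-ethynyl; (18S)-OH with propargyl; 1-OTBDPS; (1R,3S,9S,10R,11S,12R,18S)), via bis-silylated diol 31 (not isolated)
Conditions: LiBH(s-Bu)3, THF, −78 °C; then K2CO3, MeOH, 25 °C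
Reagents that add atoms: none
Why: Felkin–Anh reduction of the α-amido ketone by the bulky hydride (N anti to hydride) should give the (18S) alcohol syn to N-4, and methanolysis then removes both alkynyl silyl groups.

Step 20
Reactants: 32 diol-diyne
Product: 35 bis(α-methylene lactone) (13-methylene fused lactone and 20-methylene pendant lactone; 1-OTBDPS; (1R,3S,9S,10R,11S,12R,18S)), via mono-lactone 33 (not isolated), via mono-lactone 34 (not isolated)
Conditions: PdI2 (10 mol %), PBu3 (20 mol %), CO (7 atm), MeCN, 75 °C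
Reagents that add atoms: carbon monoxide, [C-]#[O+]
Why: Divalent palladium and CO should convert each free hydroxyl into an alkoxycarbonylpalladium species that adds syn across its own terminal alkyne, closing the ring at the internal alkyne carbon (C-14–C-13 and C-21–C-20 bonds); protonolysis of the vinyl–palladium bond then gives the exocyclic methylene and returns the catalyst. The closest known reaction is the palladium-catalysed cyclocarbonylation of homopropargylic alcohols to α-methylene-γ-butyrolactones, here run twice in one molecule. Both rings close in the 5-exo-dig mode. No stereocentre is created: the trans ring fusion follows from the anti C-11/C-12 pair fixed in step 12, and C-18 from step 19. The selectivity needed is O-11 over O-1, secured by the silyl ether on O-1, and exo over endo closure, secured by the terminal alkyne one carbon away from each carbinol.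

Step 21
Reactants: 35 bis(α-methylene lactone)
Product: 36 (1R)-1-O-(tert-butyldiphenylsilyl)-1-dihydro derivative of the target
Conditions: H2 (1 atm), RhCl(PPh3)3 (10 mol %), benzene/EtOH, 25 °C
Reagents that add atoms: none
Why: Homogeneous hydrogenation should add H2 to each exocyclic methylene from the face opposite the neighbouring ring substituent, giving the 13-methyl cis to C-1 and the 20-methyl cis to C-3.

Step 22
Reactants: 36 (1R)-1-O-(tert-butyldiphenylsilyl)-1-dihydro derivative of the target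
Product: 37 (1R)-1-dihydro derivative of the target (C-1 alcohol; all other centres as in the target)
Conditions: HF·pyridine, pyridine, THF, 0 → 25 °C
Reagents that add atoms: none
Why: Buffered fluoride should cleave the silyl ether without epimerising the α-methyl lactone centres.

Step 23
Reactants: 37 (1R)-1-dihydro derivative of the target
Product: 38 target
Conditions: Dess–Martin periodinane, NaHCO3, CH2Cl2, 0 → 25 °C
Reagents that add atoms: none
Why: Buffered Dess–Martin oxidation forms the C-1 ketone last, so the β-acyloxy ketone is never exposed to base.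

**Compound list**

1 | (S)-but-3-yn-2-ol | C[C@H](O)C#C | starting material
2 | 5-bromopent-1-ene | C=CCCCBr | starting material
3 | (S)-non-8-en-3-yn-2-ol | C[C@H](O)C#CCCCC=C | intermediate
4 | (2S,3E)-nona-3,8-dien-2-ol | C[C@H](O)/C=C/CCCC=C | intermediate
5 | butanoyl chloride | CCCC(Cl)=O | starting material
6 | (2S,3E)-nona-3,8-dien-2-yl butanoate | CCCC(=O)O[C@@H](C)/C=C/CCCC=C | intermediate
7 | (E)-O-trimethylsilyl ketene acetal of 6 | CC/C=C(/O[Si](C)(C)C)O[C@@H](C)/C=C/CCCC=C | intermediate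
8 | trimethylsilyl (2R,3R)-2-ethyl-3-[(E)-prop-1-enyl]oct-7-enoate | CC[C@@H](C(=O)O[Si](C)(C)C)[C@@H](/C=C/C)CCCC=C | intermediate
9 | (2R,3R)-2-ethyl-3-[(E)-prop-1-enyl]oct-7-enoic acid | CC[C@@H](C(O)=O)[C@@H](/C=C/C)CCCC=C | intermediate
10 | (2R,3R)-2-ethyl-3-[(E)-prop-1-enyl]oct-7-en-1-ol | CC[C@@H](CO)[C@@H](/C=C/C)CCCC=C | intermediate
11 | (2R,3R)-2-ethyl-3-[(E)-prop-1-enyl]oct-7-enal | CC[C@@H](C=O)[C@@H](/C=C/C)CCCC=C | intermediate
12 | 1-tert-butyl 2-methyl (S)-5-oxopyrrolidine-1,2-dicarboxylate | COC(=O)[C@@H]1CCC(=O)N1C(=O)OC(C)(C)C | starting material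
13 | 1-tert-butyl 2-methyl (2S,4R)-4-hydroxy-5-oxopyrrolidine-1,2-dicarboxylate | COC(=O)[C@@H]1C[C@@H](O)C(=O)N1C(=O)OC(C)(C)C | intermediate
14 | 1-tert-butyl 2-methyl (2S,4R)-4-[(tert-butyldiphenylsilyl)oxy]-5-oxopyrrolidine-1,2-dicarboxylate | COC(=O)[C@@H]1C[C@@H](O[Si](c2ccccc2)(c2ccccc2)C(C)(C)C)C(=O)N1C(=O)OC(C)(C)C | intermediate
15 | ethynyltrimethylsilane | C#C[Si](C)(C)C | starting material
16 | methyl (2S,4R)-2-[(tert-butoxycarbonyl)amino]-4-[(tert-butyldiphenylsilyl)oxy]-5-oxo-7-(trimethylsilyl)hept-6-ynoate | COC(=O)[C@@H](NC(=O)OC(C)(C)C)C[C@@H](O[Si](c1ccccc1)(c1ccccc1)C(C)(C)C)C(=O)C#C[Si](C)(C)C | intermediate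
17 | methyl (2S,4R,5R)-2-[(tert-butoxycarbonyl)amino]-4-[(tert-butyldiphenylsilyl)oxy]-5-hydroxy-7-(trimethylsilyl)hept-6-ynoate | COC(=O)[C@@H](NC(=O)OC(C)(C)C)C[C@@H](O[Si](c1ccccc1)(c1ccccc1)C(C)(C)C)[C@H](O)C#C[Si](C)(C)C | intermediate
18 | methyl (2S,4R,5R)-2-[(tert-butoxycarbonyl)amino]-4-[(tert-butyldiphenylsilyl)oxy]-5-[(methylsulfonyl)oxy]-7-(trimethylsilyl)hept-6-ynoate | COC(=O)[C@@H](NC(=O)OC(C)(C)C)C[C@@H](O[Si](c1ccccc1)(c1ccccc1)C(C)(C)C)[C@H](OS(C)(=O)=O)C#C[Si](C)(C)C | intermediate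
19 | allenylindium reagent from 18 (iodo(methanesulfonato)indium on the silyl-bearing allene terminus; (2S,4R); allene axis as in SMILES) | [In](I)(OS(C)(=O)=O)C([Si](C)(C)C)=[C@]=C([H])[C@H](O[Si](c1ccccc1)(c1ccccc1)C(C)(C)C)C[C@H](NC(=O)OC(C)(C)C)C(=O)OC | intermediate
20 | methyl (2S,4R,5R,6S,7R,8R)-2-[(tert-butoxycarbonyl)amino]-4-[(tert-butyldiphenylsilyl)oxy]-7-ethyl-6-hydroxy-8-[(E)-prop-1-enyl]-5-[(trimethylsilyl)ethynyl]tridec-12-enoate | CC[C@H]([C@@H](/C=C/C)CCCC=C)[C@H](O)[C@@H](C#C[Si](C)(C)C)[C@H](O[Si](c1ccccc1)(c1ccccc1)C(C)(C)C)C[C@H](NC(=O)OC(C)(C)C)C(=O)OC | intermediate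
21 | hydroxy dialdehyde (20 with both C=C bonds cleaved to the C-9a and C-5 aldehydes; centres as in 20) | CC[C@H]([C@@H](C=O)CCCC=O)[C@H](O)[C@@H](C#C[Si](C)(C)C)[C@H](O[Si](c1ccccc1)(c1ccccc1)C(C)(C)C)C[C@H](NC(=O)OC(C)(C)C)C(=O)OC | intermediate
22 | lactol aldehyde (cyclic hemiacetal of the C-9a aldehyde with O-11, anomer mixture; centres as in 20) | CC[C@H]1[C@@H]([C@@H](C#C[Si](C)(C)C)[C@H](O[Si](c2ccccc2)(c2ccccc2)C(C)(C)C)C[C@H](NC(=O)OC(C)(C)C)C(=O)OC)OC(O)[C@H]1CCCC=O | intermediate
23 | γ-lactone aldehyde (O-11–C-9a lactone, all-cis; centres as in 20) | CC[C@H]1[C@@H]([C@@H](C#C[Si](C)(C)C)[C@H](O[Si](c2ccccc2)(c2ccccc2)C(C)(C)C)C[C@H](NC(=O)OC(C)(C)C)C(=O)OC)OC(=O)[C@H]1CCCC=O | intermediate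
24 | ammonium trifluoroacetate of de-Boc 23 | CC[C@H]1[C@@H]([C@@H](C#C[Si](C)(C)C)[C@H](O[Si](c2ccccc2)(c2ccccc2)C(C)(C)C)C[C@H]([NH3+])C(=O)OC)OC(=O)[C@H]1CCCC=O.[O-]C(=O)C(F)(F)F | intermediate
25 | twelve-membered cyclic imine (N-4=C-5), lactone intact | CC[C@H]1[C@@H]2OC(=O)[C@H]1CCCC=N[C@@H](C[C@@H](O[Si](c3ccccc3)(c3ccccc3)C(C)(C)C)[C@@H]2C#C[Si](C)(C)C)C(=O)OC | intermediate
26 | twelve-membered secondary amine (N-4–C-5), lactone intact; C-3, C-9, C-10, C-11, C-12 as in the target, C-1 (R) | CC[C@H]1[C@@H]2OC(=O)[C@H]1CCCCN[C@@H](C[C@@H](O[Si](c3ccccc3)(c3ccccc3)C(C)(C)C)[C@@H]2C#C[Si](C)(C)C)C(=O)OC | intermediate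
27 | bridged lactam methyl ester, (1R,3S,9S,10R,11S,12R): 11-OH, 12-(trimethylsilyl)ethynyl, 1-OTBDPS, 3-CO2Me | CC[C@H]1[C@H](O)[C@@H](C#C[Si](C)(C)C)[C@H](O[Si](c3ccccc3)(c3ccccc3)C(C)(C)C)C[C@@H](C(=O)OC)N2CCCC[C@@H]1C2=O | intermediate
28 | Weinreb amide of 27 (3-C(=O)N(OMe)Me) | CC[C@H]1[C@H](O)[C@@H](C#C[Si](C)(C)C)[C@H](O[Si](c3ccccc3)(c3ccccc3)C(C)(C)C)C[C@@H](C(=O)N(C)OC)N2CCCC[C@@H]1C2=O | intermediate
29 | 3-bromo-1-(trimethylsilyl)prop-1-yne | BrCC#C[Si](C)(C)C | starting material
30 | C-18 ketone bearing CH2C≡CSiMe3 (centres as in 27) | CC[C@H]1[C@H](O)[C@@H](C#C[Si](C)(C)C)[C@H](O[Si](c3ccccc3)(c3ccccc3)C(C)(C)C)C[C@@H](C(=O)CC#C[Si](C)(C)C)N2CCCC[C@@H]1C2=O | intermediate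
31 | (18S)-alcohol with both alkynes still silylated | CC[C@H]1[C@H](O)[C@@H](C#C[Si](C)(C)C)[C@H](O[Si](c3ccccc3)(c3ccccc3)C(C)(C)C)C[C@@H]([C@@H](O)CC#C[Si](C)(C)C)N2CCCC[C@@H]1C2=O | intermediate
32 | diol-diyne, (1R,3S,9S,10R,11S,12R,18S): 11-OH/12-ethynyl, 18-OH/propargyl, 1-OTBDPS | CC[C@H]1[C@H](O)[C@@H](C#C)[C@H](O[Si](c3ccccc3)(c3ccccc3)C(C)(C)C)C[C@@H]([C@@H](O)CC#C)N2CCCC[C@@H]1C2=O | intermediate
33 | mono-lactone (fused α-methylene lactone closed, pendant chain still 18-OH/propargyl) | CC[C@H]1[C@@H]2OC(=O)C(=C)[C@H]2[C@H](O[Si](c3ccccc3)(c3ccccc3)C(C)(C)C)C[C@@H]([C@@H](O)CC#C)N2CCCC[C@@H]1C2=O | intermediate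
34 | mono-lactone (pendant α-methylene lactone closed, 11-OH/12-ethynyl still open) | CC[C@H]1[C@H](O)[C@@H](C#C)[C@H](O[Si](c3ccccc3)(c3ccccc3)C(C)(C)C)C[C@@H]([C@@H]2CC(=C)C(=O)O2)N2CCCC[C@@H]1C2=O | intermediate
35 | bis(α-methylene lactone), (1R,3S,9S,10R,11S,12R,18S), 1-OTBDPS | CC[C@H]1[C@@H]2OC(=O)C(=C)[C@H]2[C@H](O[Si](c3ccccc3)(c3ccccc3)C(C)(C)C)C[C@@H]([C@@H]2CC(=C)C(=O)O2)N2CCCC[C@@H]1C2=O | intermediate
36 | (1R)-1-O-(tert-butyldiphenylsilyl)-1-dihydro derivative of the target | CC[C@H]1[C@@H]2OC(=O)[C@@H](C)[C@H]2[C@H](O[Si](c3ccccc3)(c3ccccc3)C(C)(C)C)C[C@@H]([C@@H]2C[C@H](C)C(=O)O2)N2CCCC[C@@H]1C2=O | intermediate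
37 | (1R)-1-dihydro derivative of the target | CC[C@H]1[C@@H]2OC(=O)[C@@H](C)[C@H]2[C@H](O)C[C@@H]([C@@H]2C[C@H](C)C(=O)O2)N2CCCC[C@@H]1C2=O | intermediate
38 | target | CC[C@H]1[C@@H]2OC(=O)[C@@H](C)[C@H]2C(=O)C[C@@H]([C@@H]2C[C@H](C)C(=O)O2)N2CCCC[C@@H]1C2=O | target

**Step count**

Total step count: 23. Longest linear sequence: 18 steps (1 → 38 through steps 1–6 and 12–23); the branch from 12 (steps 7–11) joins at step 12.

**Steps most likely to fail**

Step 20 (key step). The two cyclocarbonylations may stall after the first ring, or intermolecular alkoxycarbonylation and alkyne oligomerisation may compete at the crowded C-11 hydroxyl. Fallback, setting out from 32: phosgene and pyridine (CH2Cl2, 0 °C) should give the bis(chloroformate) F6, which benzeneselenol and pyridine convert into the bis(Se-phenyl selenocarbonate) F7. Slow addition of Bu3SnH with AIBN in benzene at 80 °C then generates the two alkoxycarbonyl radicals, each closing 5-exo-dig onto its alkyne, and hydrogen transfer to the vinyl radicals returns the route at 35.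

Step 15. Intermolecular imine formation and oligomerisation may outrun closure of the twelve-membered ring, or the aldehyde may be reduced before it condenses. Fallback, setting out from 23: NaBH4 (MeOH, 0 °C) should reduce the aldehyde to the primary alcohol F3. CF3CO2H followed by 2-nitrobenzenesulfonyl chloride and Et3N gives the sulfonamide F4. PPh3 and diisopropyl azodicarboxylate at high dilution close the ring by intramolecular Mitsunobu N-alkylation to the N-sulfonyl macrocycle F5, and PhSH/K2CO3 removes the sulfonyl group, returning the route at 26.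

Step 12. Loss of allene configuration in the organoindium stage, or a mismatch between reagent and aldehyde facial preferences, may erode the anti/Felkin selectivity; the β-silyloxy group may also be eliminated. Fallback, setting out from 17: methyl chloroformate and pyridine should give the propargylic carbonate F1. CuOt-Bu/Xantphos-catalysed γ-selective borylation with bis(pinacolato)diboron (anti SN2′) gives the isolable, configurationally stable allenylboronate F2. Heating F2 with 11 in toluene (closed six-membered transition state) should give, after work-up, 20, where the route is rejoined.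

Further compounds
F1 | step 12 | methyl (2S,4R,5R)-2-[(tert-butoxycarbonyl)amino]-4-[(tert-butyldiphenylsilyl)oxy]-5-[(methoxycarbonyl)oxy]-7-(trimethylsilyl)hept-6-ynoate | COC(=O)[C@@H](NC(=O)OC(C)(C)C)C[C@@H](O[Si](c1ccccc1)(c1ccccc1)C(C)(C)C)[C@H](OC(=O)OC)C#C[Si](C)(C)C
F2 | step 12 | allenyl pinacolboronate corresponding to 19 (boron on the silyl-bearing allene terminus) | CC1(C)OB(OC1(C)C)C([Si](C)(C)C)=[C@]=C([H])[C@H](O[Si](c1ccccc1)(c1ccccc1)C(C)(C)C)C[C@H](NC(=O)OC(C)(C)C)C(=O)OC
F3 | step 15 | primary alcohol from 23 (C-5 CH2OH) | CC[C@H]1[C@@H]([C@@H](C#C[Si](C)(C)C)[C@H](O[Si](c2ccccc2)(c2ccccc2)C(C)(C)C)C[C@H](NC(=O)OC(C)(C)C)C(=O)OC)OC(=O)[C@H]1CCCCO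
F4 | step 15 | 2-nitrobenzenesulfonamide of de-Boc F3 | CC[C@H]1[C@@H]([C@@H](C#C[Si](C)(C)C)[C@H](O[Si](c2ccccc2)(c2ccccc2)C(C)(C)C)C[C@H](NS(=O)(=O)c2ccccc2[N+](=O)[O-])C(=O)OC)OC(=O)[C@H]1CCCCO
F5 | step 15 | N-(2-nitrobenzenesulfonyl) derivative of 26 | CC[C@H]1[C@@H]2OC(=O)[C@H]1CCCCN([C@@H](C[C@@H](O[Si](c3ccccc3)(c3ccccc3)C(C)(C)C)[C@@H]2C#C[Si](C)(C)C)C(=O)OC)S(=O)(=O)c1ccccc1[N+](=O)[O-]
F6 | step 20 | bis(chloroformate) of 32 | CC[C@H]1[C@H](OC(Cl)=O)[C@@H](C#C)[C@H](O[Si](c3ccccc3)(c3ccccc3)C(C)(C)C)C[C@@H]([C@@H](OC(Cl)=O)CC#C)N2CCCC[C@@H]1C2=O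
F7 | step 20 | bis(Se-phenyl selenocarbonate) of 32 | CC[C@H]1[C@H](OC(=O)[Se]c2ccccc2)[C@@H](C#C)[C@H](O[Si](c3ccccc3)(c3ccccc3)C(C)(C)C)C[C@@H]([C@@H](OC(=O)[Se]c2ccccc2)CC#C)N2CCCC[C@@H]1C2=O
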